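**Retrosynthetic overview**

1. Rings C and D form a bicyclo[3.2.1]octane: the seven-membered ring C8–C9–C11–C12–C13–C16–C15 bridged by the single carbon C14. This is the (4+3) adduct of a cyclopentadiene (C8, C15, C16, C13, C14) and a three-carbon oxyallyl cation (C9–C11–C12).
2. Key disconnection: C8–C9 and C12–C13, by intramolecular (4+3) cycloaddition of a ring A dichloromethyl ketone onto a C6-linked cyclopentadiene. Rings B and C close together and the old diene becomes ring D.
3. The chloride left at C12 is displaced by the C20 ester to give the C20–O–C12 lactone; the C11 ketone is then removed, and C17 is added at C16 by hydroboration, oxidation and Wittig methylenation.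
4. Ring A comes from a Diels–Alder reaction of methyl pentadienoate with maleic anhydride, an alkaloid-catalysed resolving methanolysis, two enolate alkylations anti to the C5 carboxyl, and osmylation.
5. The C6–C8 bond and C6 come from Arndt–Eistert homologation followed by Ireland–Claisen rearrangement of a cyclopentenyl ester; the diene is unveiled last by dehydration. Ring order: A, then B + C (with D bridged), then the lactone.

Key step: step 16

Remarks (gibberellane numbering throughout):
- Assumption: compounds 1, 4, 5 and 10 are taken as commercial.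
- The diene is left unsubstituted. A 1,3-disubstituted cyclopentadiene would also populate a 1,5-hydrogen-shift isomer whose cycloaddition bonds at C16. The plain ring has only one isomer that can react through the tether.
- The oxyallyl precursor is a dichloromethyl ketone. It ionises more readily than a chloromethyl ketone, and the chloride that remains at C12 becomes the handle for the lactone.
- LiClO4 is added in the key step so that a real cation can bridge the oxyallyl oxygen and the C20 ester.
- The stereocentres on the cyclopentene ring of 18–24 are temporary and vanish in step 15.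

Step 1
Reactants: 1 (1R,4S)-cis-4-acetoxycyclopent-2-en-1-ol
Product: 2 (1S,4R)-4-(tert-butyldimethylsilyloxy)cyclopent-2-en-1-yl acetate
Conditions: t-BuMe2SiCl, imidazole, DMF, rt
Reagents that add atoms: tert-butyldimethylsilyl chloride, CC(C)(C)[Si](C)(C)Cl
Why: Standard silylation of the free secondary alcohol, which touches no stereocentre.

Step 2
Reactants: 2 (1S,4R)-4-(tert-butyldimethylsilyloxy)cyclopent-2-en-1-yl acetate
Product: 3 (1S,4R)-4-(tert-butyldimethylsilyloxy)cyclopent-2-en-1-ol
Conditions: K2CO3, MeOH, 0 °C
Reagents that add atoms: none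
Why: Base-catalysed transesterification removes the acetate and leaves the silyl ether, freeing the carbinol that will carry the C7 ester.

Step 3
Reactants: 4 methyl (2E)-penta-2,4-dienoate; 5 maleic anhydride
Product: 6 racemic all-cis adduct, methyl 1,3-dioxo-1,3,3a,4,7,7a-hexahydro-2-benzofuran-4-carboxylate
Conditions: toluene, BHT, 90 °C
Reagents that add atoms: none
Why: Thermal Diels–Alder reaction in which endo addition to the (E)-diene places the C19 ester cis to both anhydride carbonyls (C4, C5, C10 all-cis, racemic) and leaves the alkene at C2=C3.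

Step 4
Reactants: 6 racemic all-cis anhydride
Product: 7 all-cis 2,6-bis(methoxycarbonyl)cyclohex-3-ene-1-carboxylic acid, single enantiomer (C5 acid, C4 and C10 methyl esters)
Conditions: (DHQD)2AQN (cat.), MeOH (0.55 equiv), Et2O, −20 °C, to about half conversion; acid/base extraction
Reagents that add atoms: methanol, CO
Why: Cinchona-alkaloid-catalysed alcoholysis of a cyclic anhydride run as a kinetic resolution, in which for the wanted enantiomer the catalyst-preferred carbonyl is also the unhindered one (C20, remote from the C4 ester), so that it should open to the C10 ester/C5 acid while the antipode stays as neutral anhydride; the sense of induction is inferred from meso tetrahydrophthalic anhydride and would be checked on the first run, the pseudoenantiomeric (DHQ)2AQN being the alternative.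

Step 5
Reactants: 7 all-cis hemiester
Product: 9 2,6-bis(methoxycarbonyl)-2-methylcyclohex-3-ene-1-carboxylic acid (C18 on C4, trans to the C5 carboxyl), via dilithium dienolate carboxylate 8 (not isolated)
Conditions: LiN(i-Pr)2 (2.2 equiv), THF, −78 to −40 °C; MeI, −78 °C
Reagents that add atoms: iodomethane, CI
Why: Ester dienolate α-alkylation in which, after the carboxylate, the allylic C4–H is the most acidic site and iodomethane attacks C4 anti to the neighbouring C5 carboxylate (held pseudoaxial by allylic 1,3-strain), so that C18 is trans and the C19 ester cis to the C5 carboxyl and the alkene stays at C2=C3.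

Step 6
Reactants: 9 C4-methylated hemiester; 10 2-bromo-N-methoxy-N-methylacetamide
Product: 12 C10-alkylated acid carrying the C9–C11 Weinreb amide chain, via dilithium enolate carboxylate 11 (not isolated)
Conditions: LiN(i-Pr)2 (2.2 equiv), THF/DMPU, −78 °C; 10, −78 to −20 °C
Reagents that add atoms: none
Why: Ester enolate alkylation at the only remaining enolisable ester position (the carboxylate protects C5–H), the electrophile entering anti to the C5 carboxylate so that C9 is trans and the C20 ester cis to C5, which completes the all-cis C19/C5/C20 array with both quaternary centres.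

Step 7
Reactants: 12 cyclohexene acid
Product: 13 C2,C3-cis-diol
Conditions: OsO4 (cat.), N-methylmorpholine N-oxide, acetone/H2O, rt
Reagents that add atoms: osmium tetroxide, O=[Os](=O)(=O)=O; N-methylmorpholine N-oxide, C[N+]1([O-])CCOCC1
Why: Upjohn syn-dihydroxylation, which should add to the C2=C3 face opposite the two axial esters (C19 on the allylic C4, C20 on C10) and so place both hydroxyls on the face of C18 and C9.

Step 8
Reactants: 13 diol acid
Product: 14 C2,C3-acetonide acid
Conditions: Me2C(OMe)2, PPTS, acetone, rt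
Reagents that add atoms: 2,2-dimethoxypropane, COC(C)(C)OC
Why: Acid-catalysed transketalisation onto the cis-diol, leaving the hindered C5 acid free.

Step 9
Reactants: 14 acetonide acid
Product: 16 C5 diazomethyl ketone, via acid chloride 15 (not isolated)
Conditions: 1-chloro-N,N,2-trimethylprop-1-en-1-amine, CH2Cl2, 0 °C to rt; then CH2N2 (excess), Et2O, 0 °C
Reagents that add atoms: diazomethane, C=[N+]=[N-]
Why: First half of the Arndt–Eistert homologation, the acid chloride being made under neutral conditions that spare the acetonide; the diazo carbon becomes C6.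

Step 10
Reactants: 16 diazoketone; 3 (1S,4R)-4-(tert-butyldimethylsilyloxy)cyclopent-2-en-1-ol
Product: 18 cis-4-silyloxycyclopent-2-enyl ester of the C5 acetic acid (C6H2–C7), via ketene 17 (not isolated)
Conditions: PhCO2Ag (cat.), Et3N, 3 (1.5 equiv), THF, 50 °C, dark
Reagents that add atoms: none
Why: Silver-catalysed Wolff rearrangement with retention at the migrating C5, the ketene being trapped by alcohol 3 to give the allylic ester needed for the next step.

Step 11
Reactants: 18 allylic ester
Product: 21 C6 carboxylic acid carrying the cyclopent-2-enyl ring at C6 (C6–C8 bond), via (E)-silyl ketene acetal 19 (not isolated), via trimethylsilyl ester 20 (not isolated)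
Conditions: LiN(i-Pr)2 (1.2 equiv), Me3SiCl (in situ), THF, −78 to 60 °C; then 1 M HCl
Reagents that add atoms: none
Why: Ireland–Claisen rearrangement, which forms the congested C6–C8 bond intramolecularly on the ring face that the oxygen leaves (chirality transfer from the carbinol of 3, new bond cis to the silyloxy group), the chair-like arrangement of the THF-derived (E)-ketene acetal being expected to set C6 as in the target; the more acidic ester α-CH2 is silylated in preference to the amide α-CH2.

Step 12
Reactants: 21 C7 acid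
Product: 22 C7 methyl ester
Conditions: Me3SiCHN2, MeOH/toluene, 0 °C
Reagents that add atoms: (trimethylsilyl)diazomethane, C[Si](C)(C)C=[N+]=[N-]
Why: Mild esterification of the hindered acid without base, so that C6 is not epimerised.

Step 13
Reactants: 22 Weinreb amide triester
Product: 23 dichloromethyl ketone (C9H2–C11(=O)–C12HCl2)
Conditions: CH2Cl2, LiN(i-Pr)2, THF, −95 °C; then 22; AcOH quench at −95 °C
Reagents that add atoms: dichloromethane, ClCCl
Why: Addition of dichloromethyllithium to the Weinreb amide gives a stable chelate that releases the ketone only on quench, and the three esters (two neopentyl, one α-branched) are far less reactive.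

Step 14
Reactants: 23 silyl ether
Product: 24 cyclopent-3-enol
Conditions: HF·pyridine, pyridine, THF, 0 °C to rt
Reagents that add atoms: none
Why: Buffered fluoride desilylation, compatible with the acetonide and the base-sensitive dichloromethyl ketone.

Step 15
Reactants: 24 cyclopentenol
Product: 25 ring A dichloromethyl ketone with the C6-linked cyclopentadiene (drawn as the 1-substituted isomer, in equilibrium with its 1,5-hydrogen-shift isomers)
Conditions: Burgess reagent (MeO2CN–SO2NEt3 inner salt), benzene, 50 °C; used at once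
Reagents that add atoms: none
Why: Burgess syn-elimination of the secondary homoallylic alcohol toward the ring CH2 gives a cyclopentadiene that equilibrates by 1,5-hydrogen shifts; no β-hydrogen at C6 is available to the sulfamate, so the ester-conjugated exocyclic alkene cannot form.

Step 16
Reactants: 25 cyclopentadienyl dichloromethyl ketone
Product: 27 tetracyclic C11 ketone with C12 chloride and C15=C16 alkene (rings B and C closed), via lithium-bound chloro-oxyallyl cation 26 (not isolated)
Conditions: Et3N, LiClO4, CF3CH2OH, 0 °C to rt, 5 mM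
Reagents that add atoms: none
Why: Et3N enolises the dichloromethyl ketone toward C9 and LiClO4 assists loss of chloride from C12, giving the lithium-bound chloro-oxyallyl cation 26 (C9–C11(O)–C12); this adds across C8 and C13 of the diene isomer that carries the tether on a diene terminus (the other isomers cannot reach and drain through it by 1,5-hydrogen shift) in a concerted asynchronous or stepwise (4+3) cycloaddition, the intramolecular form of the known oxyallyl cycloaddition of α-halo ketones with cyclopentadienes. Ring B closes as the five-membered tether ring through C8–C9 (5-exo attack of C9 on the diene terminus), and ring C closes as the six-membered ring of the new bicyclo[3.2.1]octene through C12–C13, the diene CH2 becoming the bridge C14 and the diene becoming ring D with the C15=C16 alkene. C8 and C9 are set together as the cis B/C junction because the Z-oxyallyl (C10 syn to oxygen, forced by the quaternary C10) can span the three-atom tether C10–C5–C6 as an unstrained envelope only in the extended arrangement (C11 over C14), and C13 follows from suprafacial bonding to the diene. The step needs bonding on the face that puts C11 syn to the axial C20 ester: Li+ bridging the oxyallyl oxygen and the C20 carbonyl holds C9–C11 eclipsed with C10–C20, and on the diene side this mode places C14H2, not the C7 ester, next to H6. The C12 chloride should settle equatorial (trans to C10) by enolisation under the amine, which is the epimer that step 17 displaces with inversion.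

Step 17
Reactants: 27 α-chloro ketone
Product: 28 C11-keto C20→C12 lactone
Conditions: NaI, DMF, 70 °C
Reagents that add atoms: none
Why: Dealkylative lactonisation by neighbouring-group participation, in which the C20 ester carbonyl, held above ring C, displaces the activated α-keto halide at C12 from the backside (inversion, oxygen ends axial and cis to C10) and iodide removes the methyl group; halide exchange also funnels any C12 epimer.

Step 18
Reactants: 28 keto lactone
Product: 29 C11 alcohol (hydroxyl expected trans to the lactone oxygen; configuration inconsequential)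
Conditions: NaBH4, MeOH/CH2Cl2, −40 to 0 °C
Reagents that add atoms: none
Why: Chemoselective borohydride reduction of the ketone in the presence of lactone and hindered esters, hydride arriving from the face away from the C15=C16 bridge.

Step 19
Reactants: 29 C11 alcohol
Product: 30 C11 O-(imidazol-1-ylthiocarbonyl) derivative
Conditions: (imidazol-1-yl)2C=S, DMAP, toluene, 90 °C
Reagents that add atoms: 1,1'-thiocarbonyldiimidazole, S=C(n1ccnc1)n1ccnc1
Why: Neutral thioacylation of the hindered secondary alcohol in preparation for radical deoxygenation.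

Step 20
Reactants: 30 thiocarbonylimidazolide
Product: 31 C11-methylene lactone with C15=C16 alkene
Conditions: Bu3SnH, AIBN, toluene, 100 °C
Reagents that add atoms: none
Why: Barton–McCombie deoxygenation, in which the C11 radical has no favourable cyclisation onto the alkene (only four-membered rings) and the β-acyloxy group at C12 is not lost from a radical.

Step 21
Reactants: 31 alkene
Product: 33 C16 alcohol (hydroxyl on the face of the C14 bridge), via B-alkyl-9-borabicyclononane 32 (not isolated)
Conditions: 9-BBN, THF, 60 °C; then H2O2, aq. NaOAc, 0 °C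
Reagents that add atoms: hydrogen peroxide, OO
Why: Hydroboration–oxidation with a bulky borane, boron going to C16 (next to the CH bridgehead C13 rather than the quaternary C8) from the open face of the strained alkene, and buffered oxidation sparing the lactone.

Step 22
Reactants: 33 C16 alcohol
Product: 34 C16 ketone
Conditions: Dess–Martin periodinane, NaHCO3, CH2Cl2, rt
Reagents that add atoms: none
Why: Mild oxidation of the secondary alcohol that removes the temporary C16 stereocentre.

Step 23
Reactants: 34 C16 ketone
Product: 35 C16 exocyclic methylene (C17), dimethyl ester acetonide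
Conditions: Ph3PCH3Br, KOt-Bu, THF, 0 to 50 °C
Reagents that add atoms: methyltriphenylphosphonium bromide, C[P+](c1ccccc1)(c1ccccc1)c1ccccc1.[Br-]
Why: Wittig methylenation of the cyclopentanone-type ketone, to which esters and lactone are inert; any base-induced equilibration at C6 should favour the target configuration, with the C7 ester away from the axial C19 group.

Step 24
Reactants: 35 dimethyl ester
Product: 36 C7,C19 diacid acetonide
Conditions: LiS(n-Pr), HMPA, rt to 50 °C; then aq. citric acid
Reagents that add atoms: none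
Why: SN2 demethylation of the two hindered methyl esters by thiolate at the methyl carbon, which does not depend on access to the acyl carbons and is much faster than attack at the secondary C12 of the lactone.

Step 25
Reactants: 36 diacid acetonide
Product: 37 CNP0212122.1 (target)
Conditions: AcOH/H2O (4:1), 50 °C
Reagents that add atoms: none
Why: Mild acidic hydrolysis of the acetonide, under conditions too weak to isomerise or hydrate the C16 methylene.

**Compound list**

1 | (1R,4S)-cis-4-acetoxycyclopent-2-en-1-ol | CC(=O)O[C@@H]1C=C[C@H](O)C1 | starting material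
2 | (1S,4R)-4-(tert-butyldimethylsilyloxy)cyclopent-2-en-1-yl acetate | CC(=O)O[C@@H]1C=C[C@H](O[Si](C)(C)C(C)(C)C)C1 | intermediate
3 | (1S,4R)-4-(tert-butyldimethylsilyloxy)cyclopent-2-en-1-ol | O[C@@H]1C=C[C@H](O[Si](C)(C)C(C)(C)C)C1 | intermediate
4 | methyl (2E)-penta-2,4-dienoate | C=C/C=C/C(=O)OC | starting material
5 | maleic anhydride | O=C1OC(=O)C=C1 | starting material
6 | all-cis methyl 1,3-dioxo-1,3,3a,4,7,7a-hexahydro-2-benzofuran-4-carboxylate (racemic; the enantiomer carried on is drawn) | COC(=O)[C@@H]1C=CC[C@@H]2C(=O)OC(=O)[C@H]12 | intermediate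
7 | all-cis 2,6-bis(methoxycarbonyl)cyclohex-3-ene-1-carboxylic acid (C5 acid; C4, C10 esters) | COC(=O)[C@@H]1C=CC[C@H](C(=O)OC)[C@@H]1C(=O)O | intermediate
8 | dilithium dienolate carboxylate of 7 | COC([O-])=C1C=CC[C@H](C(=O)OC)[C@@H]1C(=O)[O-].[Li+].[Li+] | intermediate (not isolated)
9 | 2,6-bis(methoxycarbonyl)-2-methylcyclohex-3-ene-1-carboxylic acid (three carboxyl carbons cis) | COC(=O)[C@]1(C)C=CC[C@H](C(=O)OC)[C@@H]1C(=O)O | intermediate
10 | 2-bromo-N-methoxy-N-methylacetamide | CON(C)C(=O)CBr | starting material
11 | dilithium C10 enolate carboxylate of 9 | COC(=O)[C@]1(C)C=CCC(=C([O-])OC)[C@@H]1C(=O)[O-].[Li+].[Li+] | intermediate (not isolated)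
12 | C10-alkylated acid: 6-[2-(methoxy(methyl)amino)-2-oxoethyl]-2,6-bis(methoxycarbonyl)-2-methylcyclohex-3-ene-1-carboxylic acid | COC(=O)[C@]1(C)C=CC[C@](CC(=O)N(C)OC)(C(=O)OC)[C@@H]1C(=O)O | intermediate
13 | C2,C3-cis-diol of 12 | COC(=O)[C@]1(C)[C@@H](O)[C@@H](O)C[C@](CC(=O)N(C)OC)(C(=O)OC)[C@@H]1C(=O)O | intermediate
14 | C2,C3-acetonide C5 acid | COC(=O)[C@]1(C)[C@H]2OC(C)(C)O[C@H]2C[C@](CC(=O)N(C)OC)(C(=O)OC)[C@@H]1C(=O)O | intermediate
15 | C5 acid chloride | COC(=O)[C@]1(C)[C@H]2OC(C)(C)O[C@H]2C[C@](CC(=O)N(C)OC)(C(=O)OC)[C@@H]1C(=O)Cl | intermediate (not isolated)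
16 | C5 diazomethyl ketone | COC(=O)[C@]1(C)[C@H]2OC(C)(C)O[C@H]2C[C@](CC(=O)N(C)OC)(C(=O)OC)[C@@H]1C(=O)C=[N+]=[N-] | intermediate
17 | C5 ketene (C6=C7=O) | COC(=O)[C@]1(C)[C@H]2OC(C)(C)O[C@H]2C[C@](CC(=O)N(C)OC)(C(=O)OC)[C@@H]1C=C=O | intermediate (not isolated)
18 | cis-4-silyloxycyclopent-2-enyl ester of the C5 acetic acid | COC(=O)[C@]1(C)[C@H]2OC(C)(C)O[C@H]2C[C@](CC(=O)N(C)OC)(C(=O)OC)[C@@H]1CC(=O)O[C@@H]1C=C[C@H](O[Si](C)(C)C(C)(C)C)C1 | intermediate
19 | (E)-trimethylsilyl ketene acetal of 18 | COC(=O)[C@]1(C)[C@H]2OC(C)(C)O[C@H]2C[C@](CC(=O)N(C)OC)(C(=O)OC)[C@@H]1/C=C(/O[Si](C)(C)C)O[C@@H]1C=C[C@H](O[Si](C)(C)C(C)(C)C)C1 | intermediate (not isolated)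
20 | trimethylsilyl ester of 21 | COC(=O)[C@]1(C)[C@H]2OC(C)(C)O[C@H]2C[C@](CC(=O)N(C)OC)(C(=O)OC)[C@@H]1[C@H](C(=O)O[Si](C)(C)C)[C@H]1C=CC[C@H]1O[Si](C)(C)C(C)(C)C | intermediate (not isolated)
21 | C7 acid with C6-bound cis-5-silyloxycyclopent-2-enyl ring | COC(=O)[C@]1(C)[C@H]2OC(C)(C)O[C@H]2C[C@](CC(=O)N(C)OC)(C(=O)OC)[C@@H]1[C@H](C(=O)O)[C@H]1C=CC[C@H]1O[Si](C)(C)C(C)(C)C | intermediate
22 | C7 methyl ester of 21 | COC(=O)[C@]1(C)[C@H]2OC(C)(C)O[C@H]2C[C@](CC(=O)N(C)OC)(C(=O)OC)[C@@H]1[C@H](C(=O)OC)[C@H]1C=CC[C@H]1O[Si](C)(C)C(C)(C)C | intermediate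
23 | dichloromethyl ketone silyl ether | COC(=O)[C@]1(C)[C@H]2OC(C)(C)O[C@H]2C[C@](CC(=O)C(Cl)Cl)(C(=O)OC)[C@@H]1[C@H](C(=O)OC)[C@H]1C=CC[C@H]1O[Si](C)(C)C(C)(C)C | intermediate
24 | dichloromethyl ketone cyclopent-3-enol | COC(=O)[C@]1(C)[C@H]2OC(C)(C)O[C@H]2C[C@](CC(=O)C(Cl)Cl)(C(=O)OC)[C@@H]1[C@H](C(=O)OC)[C@H]1C=CC[C@H]1O | intermediate
25 | key-step precursor: ring A dichloromethyl ketone with C6-linked cyclopenta-1,3-dien-1-yl | COC(=O)[C@]1(C)[C@H]2OC(C)(C)O[C@H]2C[C@](CC(=O)C(Cl)Cl)(C(=O)OC)[C@@H]1[C@H](C(=O)OC)C1=CC=CC1 | intermediate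
26 | chloro-oxyallyl cation (drawn as zwitterion; lithium-bound) | COC(=O)[C@]1(C)[C@H]2OC(C)(C)O[C@H]2C[C@](C=C([O-])[CH+]Cl)(C(=O)OC)[C@@H]1[C@H](C(=O)OC)C1=CC=CC1 | intermediate (not isolated)
27 | key-step product: tetracyclic C11 ketone, C12 chloride, C15=C16 alkene | C1=C[C@]23C[C@H]1[C@H](Cl)C(=O)[C@H]2[C@@]2(C[C@H](OC(C)(C)O5)[C@H]5[C@@](C)(C(=O)OC)[C@H]2[C@@H]3C(=O)OC)C(=O)OC | intermediate
28 | C11-keto C20→C12 lactone | C1=C[C@]23C[C@H]1[C@@H]1C(=O)[C@H]2[C@@]2(C[C@H](OC(C)(C)O5)[C@H]5[C@@](C)(C(=O)OC)[C@H]2[C@@H]3C(=O)OC)C(=O)O1 | intermediate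
29 | C11 alcohol lactone | C1=C[C@]23C[C@H]1[C@@H]1[C@H](O)[C@H]2[C@@]2(C[C@H](OC(C)(C)O5)[C@H]5[C@@](C)(C(=O)OC)[C@H]2[C@@H]3C(=O)OC)C(=O)O1 | intermediate
30 | C11 O-(imidazol-1-ylthiocarbonyl) lactone | C1=C[C@]23C[C@H]1[C@@H]1[C@H](OC(=S)n4ccnc4)[C@H]2[C@@]2(C[C@H](OC(C)(C)O5)[C@H]5[C@@](C)(C(=O)OC)[C@H]2[C@@H]3C(=O)OC)C(=O)O1 | intermediate
31 | C11-methylene lactone, C15=C16 alkene | C1=C[C@]23C[C@H]1[C@@H]1C[C@H]2[C@@]2(C[C@H](OC(C)(C)O5)[C@H]5[C@@](C)(C(=O)OC)[C@H]2[C@@H]3C(=O)OC)C(=O)O1 | intermediate
32 | C16 B-alkyl-9-borabicyclo[3.3.1]nonane | C6CCC7CCCC6B7[C@@H]1C[C@]23C[C@H]1[C@@H]1C[C@H]2[C@@]2(C[C@H](OC(C)(C)O5)[C@H]5[C@@](C)(C(=O)OC)[C@H]2[C@@H]3C(=O)OC)C(=O)O1 | intermediate (not isolated)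
33 | C16 alcohol | O[C@@H]1C[C@]23C[C@H]1[C@@H]1C[C@H]2[C@@]2(C[C@H](OC(C)(C)O5)[C@H]5[C@@](C)(C(=O)OC)[C@H]2[C@@H]3C(=O)OC)C(=O)O1 | intermediate
34 | C16 ketone | O=C1C[C@]23C[C@H]1[C@@H]1C[C@H]2[C@@]2(C[C@H](OC(C)(C)O5)[C@H]5[C@@](C)(C(=O)OC)[C@H]2[C@@H]3C(=O)OC)C(=O)O1 | intermediate
35 | C16 methylene dimethyl ester acetonide | C=C1C[C@]23C[C@H]1[C@@H]1C[C@H]2[C@@]2(C[C@H](OC(C)(C)O5)[C@H]5[C@@](C)(C(=O)OC)[C@H]2[C@@H]3C(=O)OC)C(=O)O1 | intermediate
36 | C7,C19 diacid acetonide | C=C1C[C@]23C[C@H]1[C@@H]1C[C@H]2[C@@]2(C[C@H](OC(C)(C)O5)[C@H]5[C@@](C)(C(=O)O)[C@H]2[C@@H]3C(=O)O)C(=O)O1 | intermediate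
37 | CNP0212122.1 | C=C1C[C@]23C[C@H]1[C@@H]1C[C@H]2[C@@]2(C[C@H](O)[C@H](O)[C@@](C)(C(=O)O)[C@H]2[C@@H]3C(=O)O)C(=O)O1 | target

**Step count**

Total: 25 steps. Longest linear sequence: 23 steps (steps 3–25, from 4 and 5); the cyclopentenol 3 (steps 1–2) joins at step 10.

**Steps most likely to fail, with fallbacks**

Step 16 (key step). The cycloaddition may bond on the other face of the oxyallyl (C11 next to C1 instead of the C20 ester) or through the compact, trans-fused mode; the cation may also be captured by trifluoroethanol or collapse by a Favorskii pathway. The fallback makes the face a matter of connectivity by closing the C20–O–C12 lactone before the cycloaddition. It sets out from 23: NaI in DMF should effect dealkylative lactonisation at the dichloromethyl carbon to give the spiro chloro keto lactone silyl ether F1. HF·pyridine then gives the spiro chloro keto lactone cyclopentenol F2, and the Burgess reagent gives the spiro chloro keto lactone cyclopentadiene F3. With Et3N in CF3CH2OH, F3 would ionise its remaining chloride (now on an acyloxy-bearing carbon) after enolisation at C9. The resulting oxyallyl lies inside the lactone ring, so the diene can reach it only from the face of C5 and only in the compact mode, and the product is 28, where the fallback rejoins the route.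

Step 11. The rearrangement may run through the boat-like instead of the chair-like arrangement, which would invert C6, and the base may attack the Weinreb amide. The fallback reverses the ring face used. It sets out from 16: Wolff rearrangement in aqueous THF gives the homologated C7 acid F4. Mitsunobu esterification of F4 with 3 (PPh3, DIAD) inverts the carbinol and gives the trans-4-silyloxycyclopent-2-enyl ester F5. Its Ireland–Claisen rearrangement bonds anti to the silyloxy group on the opposite ring face, which reverses the sense at C6 for a given transition-state shape, and gives the trans-ring C7 acid F6. From there Me3SiCHN2 gives the trans-ring methyl ester F7, dichloromethyllithium gives the trans-ring dichloromethyl ketone F8, HF·pyridine gives the trans-ring cyclopentenol F9, and Burgess dehydration returns to the route at 25, because the ring stereocentres vanish in the diene.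

Step 4. The resolving methanolysis may show a low selectivity factor, the opposite sense, or attack at the hindered carbonyl for this substituted anhydride. The fallback separates regiochemistry from resolution. It sets out from 6: NaOMe in MeOH at −20 °C opens the unhindered carbonyl to give the racemic hemiester F10. This is resolved by crystallising the (R)-1-phenylethylammonium salt F11 (or the salt of the antipodal amine, whichever carries the wanted acid in the less soluble salt), and acidification returns to the route at 7.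

**Further compounds**

F1 | step 16 | spiro chloro keto lactone silyl ether (C20–O–C12 closed before cycloaddition; C12 unassigned) | COC(=O)[C@]1(C)[C@H]2OC(C)(C)O[C@H]2C[C@@]3(CC(=O)C(Cl)OC3=O)[C@@H]1[C@H](C(=O)OC)[C@H]1C=CC[C@H]1O[Si](C)(C)C(C)(C)C
F2 | step 16 | spiro chloro keto lactone cyclopentenol | COC(=O)[C@]1(C)[C@H]2OC(C)(C)O[C@H]2C[C@@]3(CC(=O)C(Cl)OC3=O)[C@@H]1[C@H](C(=O)OC)[C@H]1C=CC[C@H]1O
F3 | step 16 | spiro chloro keto lactone cyclopentadiene | COC(=O)[C@]1(C)[C@H]2OC(C)(C)O[C@H]2C[C@@]3(CC(=O)C(Cl)OC3=O)[C@@H]1[C@H](C(=O)OC)C1=CC=CC1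
F4 | step 11 | homologated C7 acid (C5–CH2–CO2H) | COC(=O)[C@]1(C)[C@H]2OC(C)(C)O[C@H]2C[C@](CC(=O)N(C)OC)(C(=O)OC)[C@@H]1CC(=O)O
F5 | step 11 | trans-4-silyloxycyclopent-2-enyl ester | COC(=O)[C@]1(C)[C@H]2OC(C)(C)O[C@H]2C[C@](CC(=O)N(C)OC)(C(=O)OC)[C@@H]1CC(=O)O[C@H]1C=C[C@H](O[Si](C)(C)C(C)(C)C)C1
F6 | step 11 | trans-ring C7 acid | COC(=O)[C@]1(C)[C@H]2OC(C)(C)O[C@H]2C[C@](CC(=O)N(C)OC)(C(=O)OC)[C@@H]1[C@H](C(=O)O)[C@@H]1C=CC[C@H]1O[Si](C)(C)C(C)(C)C
F7 | step 11 | trans-ring methyl ester | COC(=O)[C@]1(C)[C@H]2OC(C)(C)O[C@H]2C[C@](CC(=O)N(C)OC)(C(=O)OC)[C@@H]1[C@H](C(=O)OC)[C@@H]1C=CC[C@H]1O[Si](C)(C)C(C)(C)C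
F8 | step 11 | trans-ring dichloromethyl ketone | COC(=O)[C@]1(C)[C@H]2OC(C)(C)O[C@H]2C[C@](CC(=O)C(Cl)Cl)(C(=O)OC)[C@@H]1[C@H](C(=O)OC)[C@@H]1C=CC[C@H]1O[Si](C)(C)C(C)(C)C
F9 | step 11 | trans-ring cyclopentenol | COC(=O)[C@]1(C)[C@H]2OC(C)(C)O[C@H]2C[C@](CC(=O)C(Cl)Cl)(C(=O)OC)[C@@H]1[C@H](C(=O)OC)[C@@H]1C=CC[C@H]1O
F10 | step 4 | racemic all-cis hemiester (relative configuration drawn) | COC(=O)[C@@H]1C=CC[C@H](C(=O)OC)[C@@H]1C(=O)O
F11 | step 4 | (R)-1-phenylethylammonium salt of 7 | COC(=O)[C@@H]1C=CC[C@H](C(=O)OC)[C@@H]1C(=O)[O-].C[C@@H]([NH3+])c1ccccc1
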